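We follow the L: of each charge, how much ends as J?

| flask | L | time |
|---|---|---|
| eta | 1.00 M |  |
| zeta | 1.50 M |  |
| beta | 1.00 M | 320 min |

| run | time / min | [J] / M |
|---|---|---|
| eta run | 13 | 0.184 |
| eta run | 26 | 0.355 |
| eta run | 40 | 0.467 |
| eta run | 53 | 0.507 |
| eta run | 66 | 0.560 |
| eta run | 79 | 0.566 |
| zeta run | 13 | 0.245 |
| zeta run | 26 | 0.473 |
| zeta run | 40 | 0.654 |
| zeta run | 53 | 0.760 |
| zeta run | 66 | 0.829 |
| zeta run | 79 | 0.846 |

(scatter of a reading: 0.008 M)

- how the opening rate goes with [L] round the charge of the eta run: the exponent of the rate at two percent of L gone to J (one fixed amount of J, the same in the runs compared)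
- J in the beta run at 320 min, as a share of the L charged

- Overall: L -> J.
- Constant volume, constant temperature.
- A reading of a species includes what of it is bound.
- An order is taken over about fifteen percent of the charge, up and down.

We fold each run into one number, the plateau share, meaning the mean over both runs of the last [J] divided by the L charged, which says what part of a charge comes out as J: 56.5%. To test whether one number is enough, we compare the runs: the eta run gives 56.6% and the zeta run 56.4%, so the share holds while the charge changes by a factor of 1.50. But the zeta run still rose by 0.0170 M in its last step, more than the scatter of 0.008 M, so for the beta run, with the charge of the eta run and 320 min to go, we expect a little above 56.5%. The readings at 13 min give us an order of 0.706, but that is an average across the two charges.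

The forecast gives an order of 0.72 and, for the beta run, 59%, the latter on the ground that “Both runs flatten at nearly the same fraction”.

The flask gives 58.9% and an order of 0.51.

    L ⇌ X (0.03726 min⁻¹, 0.01572 min⁻¹)
    X → J (0.5088 min⁻¹)
    L → Ze (0.02520 min⁻¹)
    2 L ⇌ L2, settled at all times (0.7980 M⁻¹)

In the beta run, the missing 41.1% of the charge is L turned into Ze. The plateau share is therefore a branching share: the constants give J 58.9% of the L consumed, against the 56.5% we read at the last readings. The simulated beta run without that step shows the same rule, for there the share of J rises to >99.9%.

The runs come from a simulation for substances that don't exist, and the scatter is random.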